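**Assumption:** the stereocentre is (S) as read from the SMILES; small reagents (t-BuOOH, MOMCl, n-BuLi and the like) are unnumbered. The enantiopurity of the product is that of the Sharpless step (about 91–95% ee for geraniol), so a truly single enantiomer needs an ee upgrade or the stoichiometric variant.

## Retrosynthetic overview

1. Target 10 ⇒ bis-MOM β-hydroxy ketone 9 (phenol deprotection) ⇒ 1-aryl-1,3-diol 8 (benzylic oxidation).
2. 8 ⇒ aryl epoxy carbinol 7 by hydroxyl-directed hydride opening; the epoxide carries the tertiary C–O stereocentre in masked form.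
3. 7 ⇒ aryllithium 6 (from dibromide 5) plus epoxy aldehyde 3 (aryl–carbonyl carbon bond).
4. 3 ⇒ geraniol 1 by Sharpless asymmetric epoxidation, which sets the only stereocentre.
5. Rings: the benzene ring is bought intact; the only ring made is a transient oxirane (formed in step 1, opened in step 5).

## Route

Step 1
Reactants: 1 geraniol, (E)-3,7-dimethylocta-2,6-dien-1-ol
Product: 2 (2S,3S)-2,3-epoxygeraniol, [(2S,3S)-3-methyl-3-(4-methylpent-3-en-1-yl)oxiran-2-yl]methanol
Conditions: Ti(OiPr)4 (5 mol %), L-(+)-diethyl tartrate (7.5 mol %), t-BuOOH (2 equiv), 4 Å MS, CH2Cl2, −20 °C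
Reagents that add atoms: tert-butyl hydroperoxide, CC(C)(C)OO
Why: Sharpless asymmetric epoxidation; only the allylic alcohol binds the titanium tartrate catalyst, so the 2,3-alkene alone is epoxidized, and L-(+)-DET gives the (2S,3S)-epoxide, whose C3 is the future tertiary carbinol.

Step 2
Reactants: 2 (2S,3S)-2,3-epoxygeraniol
Product: 3 (2R,3S)-3-methyl-3-(4-methylpent-3-en-1-yl)oxirane-2-carbaldehyde
Conditions: TEMPO (10 mol %), PhI(OAc)2 (1.1 equiv), CH2Cl2, rt; used promptly after a short silica plug
Reagents that add atoms: none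
Why: Oxoammonium (TEMPO) oxidation stops at the aldehyde under near-neutral conditions, leaving the epoxide, its configuration (the descriptor at C2 changes only by CIP priority) and the remote alkene untouched.

Step 3
Reactants: 4 2,5-dibromobenzene-1,4-diol (2,5-dibromohydroquinone)
Product: 5 1,4-dibromo-2,5-bis(methoxymethoxy)benzene
Conditions: MOMCl (3 equiv), K2CO3 (4 equiv), DMF, 0 °C → rt
Reagents that add atoms: chloromethyl methyl ether (MOMCl), COCCl
Why: Williamson-type O-alkylation of both phenols gives the bis-MOM acetal, which tolerates organolithium, hydride and oxidation conditions and stabilizes the ortho-lithio species.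

Step 4
Reactants: 5 1,4-dibromo-2,5-bis(methoxymethoxy)benzene; 3 (2R,3S)-3-methyl-3-(4-methylpent-3-en-1-yl)oxirane-2-carbaldehyde
Product: 7 (4-bromo-2,5-bis(methoxymethoxy)phenyl)[(2S,3S)-3-methyl-3-(4-methylpent-3-en-1-yl)oxiran-2-yl]methanol (epimer mixture at the carbinol carbon), via aryllithium 6 (not isolated)
Conditions: 5 (1.2 equiv), n-BuLi (1.15 equiv), THF, −78 °C, 30 min; then 3 (1.0 equiv), −78 °C, 1 h; H2O quench
Reagents that add atoms: n-butyllithium, CCCC[Li] (supplies the lithium of 6; none of its atoms remain in 7)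
Why: Bromine–lithium exchange at −78 °C stops after one exchange with one equivalent of n-BuLi, and the aryllithium adds 1,2 to the aldehyde faster than it touches the epoxide; the new carbinol centre is formed unselectively but is erased in step 6.

Step 5
Reactants: 7 aryl epoxy carbinol (epimer mixture)
Product: 8 (1RS,3S)-1-[4-bromo-2,5-bis(methoxymethoxy)phenyl]-3,7-dimethyloct-6-ene-1,3-diol
Conditions: NaAlH2(OCH2CH2OMe)2 (Red-Al, 2.5 equiv), THF, 0 °C → rt; then H2O, 1 M NaOH
Reagents that add atoms: none
Why: Hydroxyl-directed reductive epoxide opening; the alkoxyaluminate delivers hydride intramolecularly to C2 (1,3-diol selectivity), and the tertiary C3–O bond is never broken, so the (S) configuration is retained while the aryl bromide and MOM ethers are inert at this temperature.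

Step 6
Reactants: 8 (1RS,3S)-1-aryl-1,3-diol
Product: 9 (3S)-1-[4-bromo-2,5-bis(methoxymethoxy)phenyl]-3-hydroxy-3,7-dimethyloct-6-en-1-one
Conditions: Dess–Martin periodinane (1.3 equiv), pyridine (3 equiv), CH2Cl2, 0 °C → rt
Reagents that add atoms: none
Why: Dess–Martin oxidation converts the secondary benzylic alcohol of both epimers into the aryl ketone, while the tertiary alcohol cannot be oxidized and the pyridine buffer protects the MOM ethers and the aldol from acid.

Step 7
Reactants: 9 bis-MOM β-hydroxy ketone
Product: 10 (3S)-1-(4-bromo-2,5-dihydroxyphenyl)-3-hydroxy-3,7-dimethyloct-6-en-1-one (target)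
Conditions: HCl (about 1 M), MeOH/THF, 0 °C → rt, under Ar; stopped at full conversion, NaHCO3 work-up
Reagents that add atoms: none
Why: Acid-catalysed transacetalization cleaves both aryl MOM ethers to dimethoxymethane (the one ortho to the ketone fastest), and dilute acid at room temperature leaves the non-allylic tertiary alcohol, the trisubstituted alkene and the stereocentre intact.

## Compound list

1 | geraniol, (E)-3,7-dimethylocta-2,6-dien-1-ol | CC(C)=CCC/C(C)=C/CO | starting material
2 | (2S,3S)-2,3-epoxygeraniol | CC(C)=CCC[C@]1(C)O[C@H]1CO | intermediate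
3 | (2R,3S)-3-methyl-3-(4-methylpent-3-en-1-yl)oxirane-2-carbaldehyde | CC(C)=CCC[C@]1(C)O[C@H]1C=O | intermediate
4 | 2,5-dibromobenzene-1,4-diol | Oc1cc(Br)c(O)cc1Br | starting material
5 | 1,4-dibromo-2,5-bis(methoxymethoxy)benzene | COCOc1cc(Br)c(OCOC)cc1Br | intermediate
6 | [4-bromo-2,5-bis(methoxymethoxy)phenyl]lithium | [Li]c1cc(OCOC)c(Br)cc1OCOC | intermediate (not isolated)
7 | (4-bromo-2,5-bis(methoxymethoxy)phenyl)[(2S,3S)-3-methyl-3-(4-methylpent-3-en-1-yl)oxiran-2-yl]methanol, carbinol epimers | CC(C)=CCC[C@]1(C)O[C@H]1C(O)c1cc(OCOC)c(Br)cc1OCOC | intermediate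
8 | (1RS,3S)-1-[4-bromo-2,5-bis(methoxymethoxy)phenyl]-3,7-dimethyloct-6-ene-1,3-diol | CC(C)=CCC[C@](C)(O)CC(O)c1cc(OCOC)c(Br)cc1OCOC | intermediate
9 | (3S)-1-[4-bromo-2,5-bis(methoxymethoxy)phenyl]-3-hydroxy-3,7-dimethyloct-6-en-1-one | CC(C)=CCC[C@](C)(O)CC(=O)c1cc(OCOC)c(Br)cc1OCOC | intermediate
10 | (3S)-1-(4-bromo-2,5-dihydroxyphenyl)-3-hydroxy-3,7-dimethyloct-6-en-1-one | CC(C)=CCC[C@](C)(O)CC(=O)c1cc(O)c(Br)cc1O | target

## Step count and risks

Total steps: 7. Longest linear sequence: 6 (steps 1, 2, 4, 5, 6, 7 from geraniol); step 3 is a one-step side branch.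

**Step 4** is exposed because the α,β-epoxy aldehyde 3 is labile and the coupling depends on a clean single bromine–lithium exchange. The fallback sets out from 2 and comes back to the route at 9. Open 2 with NaAlH2(OCH2CH2OMe)2 (THF, 0 °C) to (S)-3,7-dimethyloct-6-ene-1,3-diol F1. Oxidize its primary alcohol with TEMPO/PhI(OAc)2 in MeCN–H2O to (S)-3-hydroxy-3,7-dimethyloct-6-enoic acid F2. Couple with MeNHOMe·HCl (EDC·HCl, HOBt, i-Pr2NEt) to the Weinreb amide (S)-3-hydroxy-N-methoxy-N,3,7-trimethyloct-6-enamide F3. Acylate aryllithium 6 (2.3 equiv, THF, −78 °C; the first equivalent only deprotonates the tertiary OH) with F3, which gives 9 directly and bypasses 3, 7 and 8 without lengthening the sequence.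

**Step 5** may give imperfect regiocontrol with the secondary benzylic carbinol, or some C–Br reduction if it has to be warmed. The fallback sets out from 7 and comes back at 9. Oxidize 7 first (Dess–Martin periodinane, pyridine, CH2Cl2) to the epoxy ketone (4-bromo-2,5-bis(methoxymethoxy)phenyl)[(2R,3S)-3-methyl-3-(4-methylpent-3-en-1-yl)oxiran-2-yl]methanone F4. Then cleave its α C–O bond by single-electron reduction with SmI2 (2.1 equiv, THF/MeOH, −90 °C, quenched cold). This gives the β-hydroxy ketone 9 with the β-centre untouched, replacing the hydride opening by a reductive opening at the ketone oxidation level. Its own risk is the para-bromoaryl ketyl (loss of bromide, over-reduction).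

**Step 7** risks acid-induced dehydration of the tertiary aldol and ring closure onto the ortho phenol (chromanone) or onto the alkene. The fallback sets out from 9 and comes back at 10. Use a non-protic transprotection: TMSOTf/2,2′-bipyridyl (CH2Cl2, 0 °C → rt) converts both aryl MOM ethers, and the tertiary OH, into trimethylsilyl ethers. This gives (3S)-1-[4-bromo-2,5-bis(trimethylsilyloxy)phenyl]-3,7-dimethyl-3-(trimethylsilyloxy)oct-6-en-1-one F5. Brief treatment with citric acid in MeOH at 0 °C then frees all three hydroxyls under far milder conditions than acetal hydrolysis, giving 10.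

## Further compounds

F1 | step 4 | (S)-3,7-dimethyloct-6-ene-1,3-diol | CC(C)=CCC[C@](C)(O)CCO
F2 | step 4 | (S)-3-hydroxy-3,7-dimethyloct-6-enoic acid | CC(C)=CCC[C@](C)(O)CC(=O)O
F3 | step 4 | (S)-3-hydroxy-N-methoxy-N,3,7-trimethyloct-6-enamide | CC(C)=CCC[C@](C)(O)CC(=O)N(C)OC
F4 | step 5 | (4-bromo-2,5-bis(methoxymethoxy)phenyl)[(2R,3S)-3-methyl-3-(4-methylpent-3-en-1-yl)oxiran-2-yl]methanone | CC(C)=CCC[C@]1(C)O[C@H]1C(=O)c1cc(OCOC)c(Br)cc1OCOC
F5 | step 7 | (3S)-1-[4-bromo-2,5-bis(trimethylsilyloxy)phenyl]-3,7-dimethyl-3-(trimethylsilyloxy)oct-6-en-1-one | CC(C)=CCC[C@](C)(O[Si](C)(C)C)CC(=O)c1cc(O[Si](C)(C)C)c(Br)cc1O[Si](C)(C)C
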